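**Plan**
Atom labels: ring C1 (angeloyloxy carbon), C2=C3 (C3 carries the methyl), C4 (acetoxy carbon), C5 (CH2), C6; side chain C7 (CHMe), C8, C9 (acetoxy carbon), C10=C11.
Retrosynthesis: the three ester C–O bonds are cut first (angelate on O1, acetates on O4 and O9). A formyl group is then put back on C5 and the ring is cut across C1–C6 and C4–C5 (retro-[4+2]). The enal is cut at C9–C10 back to (S)-citronellal and an isobutenyl unit.
Enabling feature: the ring is a cyclohex-2-ene with oxygen on both allylic carbons (C1 and C4, cis), an unsubstituted C5 next to C4, and the C6 side chain trans to both oxygens. This is the imprint of an endo [4+2] between an (E,E)-1,4-dioxygenated 2-methyldiene and an (E)-enal whose formyl group on C5 is traceless.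
Forward: the chain is built first (citronellal to enal 9, six steps) and the diene 11 in one step. The only ring is closed last by an amine-catalysed Diels–Alder reaction, followed by decarbonylation and ester adjustment.
Stereochemistry: C7 comes from (S)-citronellal and C9 from a CBS reduction. C1, C4 and C6 come from the cycloaddition (diene and enal geometry, endo rule, face control by the (5S)-imidazolidinone). The angelate geometry comes from angelic acid.

Key step: step 8

Assumption: (S)-citronellal of high enantiomeric purity and (E)-4-acetoxy-2-methylbut-2-enal are taken as purchasable.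

**Step 1**
Reactants: 1 (S)-citronellal; 2 2-methylprop-1-en-1-ylmagnesium bromide
Product: 3 (6S)-2,6,10-trimethylundeca-2,9-dien-4-ol as a mixture of C4 epimers
Conditions: THF, −78 to 0 °C; aq NH4Cl
Reagents that add atoms: none
Why: Grignard 1,2-addition of the alkenylmagnesium reagent to the aldehyde should give the secondary allylic alcohol; the new carbinol centre is not controlled here and is erased in step 2.

**Step 2**
Reactants: 3 (6S)-2,6,10-trimethylundeca-2,9-dien-4-ol
Product: 4 (6S)-2,6,10-trimethylundeca-2,9-dien-4-one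
Conditions: Dess–Martin periodinane, CH2Cl2, 0 °C to rt
Reagents that add atoms: none
Why: Dess–Martin oxidation of a secondary allylic alcohol to the enone is mild and should leave both trisubstituted alkenes and the methyl-bearing stereocentre untouched.

**Step 3**
Reactants: 4 (6S)-2,6,10-trimethylundeca-2,9-dien-4-one
Product: 5 (4R,6S)-2,6,10-trimethylundeca-2,9-dien-4-ol
Conditions: (S)-2-methyl-CBS-oxazaborolidine (0.2 equiv), catecholborane, toluene, −78 °C; aq NaOH work-up
Reagents that add atoms: none
Why: Corey–Bakshi–Shibata reduction; with the alkenyl group as the large and the CH2 group as the small substituent, the (S)-oxazaborolidine should deliver hydride to the face that gives the (4R) allylic alcohol (reagent control), and catecholborane at low temperature avoids alkene hydroboration.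

**Step 4**
Reactants: 5 (4R,6S)-2,6,10-trimethylundeca-2,9-dien-4-ol
Product: 6 tert-butyldimethyl{[(4R,6S)-2,6,10-trimethylundeca-2,9-dien-4-yl]oxy}silane
Conditions: TBSCl, imidazole, DMF, rt
Reagents that add atoms: tert-butyldimethylsilyl chloride, CC(C)(C)[Si](C)(C)Cl
Why: Standard silylation of a secondary alcohol protects the future C9 oxygen through the oxidation, cycloaddition and decarbonylation steps.

**Step 5**
Reactants: 6 tert-butyldimethyl{[(4R,6S)-2,6,10-trimethylundeca-2,9-dien-4-yl]oxy}silane
Product: 8 (4S,6R)-6-(tert-butyldimethylsilyloxy)-4,8-dimethylnon-7-enal, via secondary ozonide 7 (not isolated)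
Conditions: O3 (1.0 equiv, titrated), CH2Cl2, −78 °C; then PPh3, −78 °C to rt
Reagents that add atoms: ozone, [O-][O+]=O
Why: Ozonolysis with reductive work-up; the isolated electron-rich trisubstituted alkene should react ahead of the alkene bearing the allylic silyloxy group (inductively deactivated and shielded), as in the terminal-selective ozonolysis of geranyl esters, when one equivalent of ozone is used.

**Step 6**
Reactants: 8 (4S,6R)-6-(tert-butyldimethylsilyloxy)-4,8-dimethylnon-7-enal
Product: 9 (2E,4R,6R)-6-(tert-butyldimethylsilyloxy)-4,8-dimethylnona-2,7-dienal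
Conditions: IBX (1.3 equiv), DMSO–fluorobenzene, 65 °C
Reagents that add atoms: none
Why: IBX-mediated α,β-dehydrogenation of an aldehyde should give the conjugated (E)-enal; only a slight excess of oxidant is used so that the γ-hydrogen at the methyl stereocentre is not removed by a second dehydrogenation.

**Step 7**
Reactants: 10 (E)-4-acetoxy-2-methylbut-2-enal
Product: 11 (1E,3E)-4-(tert-butyldimethylsilyloxy)-3-methylbuta-1,3-dien-1-yl acetate
Conditions: TBSOTf, Et3N, CH2Cl2, −78 to 0 °C
Reagents that add atoms: tert-butyldimethylsilyl trifluoromethanesulfonate, CC(C)(C)[Si](C)(C)OS(=O)(=O)C(F)(F)F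
Why: Soft enolisation (O-silylation of the enal, then γ-deprotonation by Et3N) gives the silyl dienol ether; the s-trans enal places the silyloxy group trans to the diene chain and allylic strain with the C3 methyl forces the acetoxy group outside, so the (1E,3E) isomer should dominate.

**Step 8**
Reactants: 9 (2E,4R,6R)-6-(tert-butyldimethylsilyloxy)-4,8-dimethylnona-2,7-dienal; 11 (1E,3E)-4-(tert-butyldimethylsilyloxy)-3-methylbuta-1,3-dien-1-yl acetate
Product: 14 (1S,4R,5R,6R)-4-(tert-butyldimethylsilyloxy)-6-[(2R,4R)-4-(tert-butyldimethylsilyloxy)-6-methylhept-5-en-2-yl]-5-formyl-3-methylcyclohex-2-en-1-yl acetate, via enal iminium ion 12 (not isolated), via cycloadduct iminium ion 13 (not isolated)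
Conditions: first-generation MacMillan catalyst (5S)-5-benzyl-2,2,3-trimethylimidazolidin-4-one·HCl (20 mol %), 11 (2 equiv), CH3CN–H2O (95:5), −20 °C
Reagents that add atoms: water, O
Why: The amine salt condenses with enal 9 to the (E)-iminium ion 12, whose lowered LUMO undergoes an endo [4+2] cycloaddition (asynchronous, C1–C6 bond leading) with the electron-rich diene 11, and hydrolysis of iminium ion 13 releases 14 and the catalyst; the closest known reaction type is the iminium-catalysed Diels–Alder reaction of enals with acyclic 1-acyloxy dienes. The six-membered ring closes by an intermolecular, untethered [4+2] that forms C1–C6 and C4–C5 suprafacially on both partners and leaves the C2=C3 double bond from the central bond of the diene. C1 and C4 become cis because both oxygens are outside substituents of the (E,E)-diene, and C6 becomes trans to both because the formyl group sits endo (cis to O4) and the side chain is trans to it in the (E)-enal. The absolute sense comes from the benzyl group of the (5S)-catalyst, which covers the Re face of C5 in 12 so that the diene adds to the C5 Si (C6 Re) face, a reagent control expected to override the weak bias of the C7 stereocentre; the C5 centre is temporary. The step needs regio-, endo- and 1,4-selectivity: the silyloxy group on C4 is a much stronger donor than the acetoxy group on C1 and makes C1 the nucleophilic terminus that pairs with the electrophilic β-carbon C6, and iminium activation directs attack to the C=C bond and not to the carbonyl carbon.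

**Step 9**
Reactants: 14 the formyl cycloadduct
Product: 15 (1S,4R,6S)-4-(tert-butyldimethylsilyloxy)-6-[(2R,4R)-4-(tert-butyldimethylsilyloxy)-6-methylhept-5-en-2-yl]-3-methylcyclohex-2-en-1-yl acetate
Conditions: RhCl(PPh3)3 (1.1 equiv), toluene, 110 °C
Reagents that add atoms: none
Why: Tsuji–Wilkinson decarbonylation (oxidative addition of the formyl C–H bond to rhodium, CO extrusion, C–H reductive elimination) removes the helper group; C5 becomes a plain methylene, so its configuration is of no consequence, and no other stereocentre is touched.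

**Step 10**
Reactants: 15 the C1 acetate
Product: 16 (1S,4R,6S)-4-(tert-butyldimethylsilyloxy)-6-[(2R,4R)-4-(tert-butyldimethylsilyloxy)-6-methylhept-5-en-2-yl]-3-methylcyclohex-2-en-1-ol
Conditions: K2CO3 (0.2 equiv), MeOH, 0 °C to rt
Reagents that add atoms: none
Why: Base-catalysed transesterification (methanolysis) removes the only ester present, the C1 acetate, while both silyl ethers are stable to K2CO3 in methanol.

**Step 11**
Reactants: 16 the C1 alcohol; 17 angelic acid ((Z)-2-methylbut-2-enoic acid)
Product: 19 (1S,4R,6S)-4-(tert-butyldimethylsilyloxy)-6-[(2R,4R)-4-(tert-butyldimethylsilyloxy)-6-methylhept-5-en-2-yl]-3-methylcyclohex-2-en-1-yl (Z)-2-methylbut-2-enoate, via mixed anhydride 18 (not isolated)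
Conditions: 17, 2,4,6-trichlorobenzoyl chloride, Et3N, toluene, rt; then 16, 80 °C (no DMAP)
Reagents that add atoms: none
Why: Yamaguchi esterification through mixed anhydride 18 in warm toluene without DMAP is a known way to acylate hindered secondary alcohols with angelic acid with little Z-to-E isomerisation, and C1 keeps its configuration because the acyl–oxygen bond is the one formed.

**Step 12**
Reactants: 19 the angelate bis-silyl ether
Product: 20 (1S,4R,6S)-4-hydroxy-6-[(2R,4R)-4-hydroxy-6-methylhept-5-en-2-yl]-3-methylcyclohex-2-en-1-yl (Z)-2-methylbut-2-enoate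
Conditions: HF·pyridine, pyridine, THF, 0 °C to rt
Reagents that add atoms: none
Why: Fluoride-mediated desilylation under buffered conditions should free the C4 and C9 hydroxyls without acyl migration or isomerisation of the angelate.

**Step 13**
Reactants: 20 the diol
Product: 21 (1S,4R,6S)-4-acetoxy-6-[(2R,4R)-4-acetoxy-6-methylhept-5-en-2-yl]-3-methylcyclohex-2-en-1-yl (Z)-2-methylbut-2-enoate
Conditions: Ac2O, pyridine, DMAP (cat.), CH2Cl2, 0 °C to rt
Reagents that add atoms: acetic anhydride, CC(=O)OC(C)=O
Why: DMAP-catalysed acetylation of the two secondary allylic alcohols, with retention at C4 and C9, should give the target.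

**Compound list**
1 | (S)-citronellal | CC(C)=CCC[C@H](C)CC=O | starting material
2 | 2-methylprop-1-en-1-ylmagnesium bromide | CC(C)=C[Mg]Br | starting material
3 | (6S)-2,6,10-trimethylundeca-2,9-dien-4-ol (C4 epimers) | CC(C)=CCC[C@H](C)CC(O)C=C(C)C | intermediate
4 | (6S)-2,6,10-trimethylundeca-2,9-dien-4-one | CC(C)=CCC[C@H](C)CC(=O)C=C(C)C | intermediate
5 | (4R,6S)-2,6,10-trimethylundeca-2,9-dien-4-ol | CC(C)=CCC[C@H](C)C[C@H](C=C(C)C)O | intermediate
6 | tert-butyldimethyl{[(4R,6S)-2,6,10-trimethylundeca-2,9-dien-4-yl]oxy}silane | CC(C)=CCC[C@H](C)C[C@H](C=C(C)C)O[Si](C)(C)C(C)(C)C | intermediate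
7 | secondary ozonide (1,2,4-trioxolane) of the 9,10-alkene of 6 (not isolated) | CC1(C)OOC(CC[C@H](C)C[C@H](C=C(C)C)O[Si](C)(C)C(C)(C)C)O1 | intermediate
8 | (4S,6R)-6-(tert-butyldimethylsilyloxy)-4,8-dimethylnon-7-enal | O=CCC[C@H](C)C[C@H](C=C(C)C)O[Si](C)(C)C(C)(C)C | intermediate
9 | (2E,4R,6R)-6-(tert-butyldimethylsilyloxy)-4,8-dimethylnona-2,7-dienal | O=C/C=C/[C@H](C)C[C@H](C=C(C)C)O[Si](C)(C)C(C)(C)C | intermediate
10 | (E)-4-acetoxy-2-methylbut-2-enal | CC(=O)OC/C=C(\C)C=O | starting material
11 | (1E,3E)-4-(tert-butyldimethylsilyloxy)-3-methylbuta-1,3-dien-1-yl acetate | CC(=O)O/C=C/C(C)=C/O[Si](C)(C)C(C)(C)C | intermediate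
12 | iminium chloride of enal 9 and the (5S)-imidazolidinone (not isolated) | CN1C(=O)[C@H](Cc2ccccc2)[N+](=C/C=C/[C@H](C)C[C@H](C=C(C)C)O[Si](C)(C)C(C)(C)C)C1(C)C.[Cl-] | intermediate
13 | iminium chloride of cycloadduct 14 and the (5S)-imidazolidinone (not isolated) | CC(=O)O[C@@H]1C=C(C)[C@H](O[Si](C)(C)C(C)(C)C)[C@H](C=[N+]2[C@@H](Cc3ccccc3)C(=O)N(C)C2(C)C)[C@H]1[C@H](C)C[C@H](C=C(C)C)O[Si](C)(C)C(C)(C)C.[Cl-] | intermediate
14 | (1S,4R,5R,6R)-4-(tert-butyldimethylsilyloxy)-6-[(2R,4R)-4-(tert-butyldimethylsilyloxy)-6-methylhept-5-en-2-yl]-5-formyl-3-methylcyclohex-2-en-1-yl acetate | CC(=O)O[C@@H]1C=C(C)[C@H](O[Si](C)(C)C(C)(C)C)[C@H](C=O)[C@H]1[C@H](C)C[C@H](C=C(C)C)O[Si](C)(C)C(C)(C)C | intermediate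
15 | (1S,4R,6S)-4-(tert-butyldimethylsilyloxy)-6-[(2R,4R)-4-(tert-butyldimethylsilyloxy)-6-methylhept-5-en-2-yl]-3-methylcyclohex-2-en-1-yl acetate | CC(=O)O[C@@H]1C=C(C)[C@H](O[Si](C)(C)C(C)(C)C)C[C@H]1[C@H](C)C[C@H](C=C(C)C)O[Si](C)(C)C(C)(C)C | intermediate
16 | (1S,4R,6S)-4-(tert-butyldimethylsilyloxy)-6-[(2R,4R)-4-(tert-butyldimethylsilyloxy)-6-methylhept-5-en-2-yl]-3-methylcyclohex-2-en-1-ol | O[C@@H]1C=C(C)[C@H](O[Si](C)(C)C(C)(C)C)C[C@H]1[C@H](C)C[C@H](C=C(C)C)O[Si](C)(C)C(C)(C)C | intermediate
17 | angelic acid, (Z)-2-methylbut-2-enoic acid | C/C=C(/C)C(O)=O | starting material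
18 | angelic 2,4,6-trichlorobenzoic mixed anhydride (not isolated) | C/C=C(/C)C(=O)OC(=O)c1c(Cl)cc(Cl)cc1Cl | intermediate
19 | (1S,4R,6S)-4-(tert-butyldimethylsilyloxy)-6-[(2R,4R)-4-(tert-butyldimethylsilyloxy)-6-methylhept-5-en-2-yl]-3-methylcyclohex-2-en-1-yl (Z)-2-methylbut-2-enoate | C/C=C(/C)C(=O)O[C@@H]1C=C(C)[C@H](O[Si](C)(C)C(C)(C)C)C[C@H]1[C@H](C)C[C@H](C=C(C)C)O[Si](C)(C)C(C)(C)C | intermediate
20 | (1S,4R,6S)-4-hydroxy-6-[(2R,4R)-4-hydroxy-6-methylhept-5-en-2-yl]-3-methylcyclohex-2-en-1-yl (Z)-2-methylbut-2-enoate | C/C=C(/C)C(=O)O[C@@H]1C=C(C)[C@H](O)C[C@H]1[C@H](C)C[C@H](C=C(C)C)O | intermediate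
21 | (1S,4R,6S)-4-acetoxy-6-[(2R,4R)-4-acetoxy-6-methylhept-5-en-2-yl]-3-methylcyclohex-2-en-1-yl (Z)-2-methylbut-2-enoate | C/C=C(/C)C(=O)O[C@@H]1C=C(C)[C@H](OC(C)=O)C[C@H]1[C@H](C)C[C@H](C=C(C)C)OC(C)=O | target

**Step count and risks**
Total steps: 13. Longest linear sequence: 12 (steps 1 to 6 and 8 to 13; step 7 is the one-step diene branch).

Steps most likely to fail:

1. Step 8. The silyl dienol ether may hydrolyse under the aqueous acidic amine-salt conditions before it cycloadds. The β-branched iminium ion may react too slowly. The methyl stereocentre may be lost through dienamine formation. The product may lose silanol by β-elimination. Fallback (auxiliary control under Lewis acid, no amine): it sets out from enal 9. Pinnick oxidation (NaClO2, NaH2PO4, 2-methylbut-2-ene, t-BuOH–H2O) should give (2E,4R,6R)-6-(tert-butyldimethylsilyloxy)-4,8-dimethylnona-2,7-dienoic acid F1. Pivaloyl chloride and Et3N in THF convert it into the mixed pivalic anhydride F2, which acylates lithiated (S)-4-benzyloxazolidin-2-one to the N-enoyl oxazolidinone F3. Cycloaddition of F3 with diene 11 promoted by Me2AlCl in CH2Cl2 at −78 °C should proceed through the chelated s-cis imide, whose benzyl group leaves the same C5 Si face open, and give the endo imide cycloadduct F4. Excess LiOH–H2O2 in THF–H2O removes the auxiliary and the C1 acetate to give the hydroxy acid F5. Photocatalytic hydrodecarboxylation (9-mesityl-10-methylacridinium tetrafluoroborate, PhSSPh, i-Pr2NEt, trifluoroethanol, blue light) replaces the carboxyl group by hydrogen and comes back to the route at alcohol 16.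

2. Step 9. Decarbonylation of the hindered secondary aldehyde may be slow, and at the temperature needed β-elimination of silanol or alkene migration may compete. Fallback (radical decarboxylation in place of the rhodium reaction): it sets out from 14. Pinnick oxidation (NaClO2, NaH2PO4, 2-methylbut-2-ene) should give the C5 carboxylic acid F6. The same photocatalytic hydrodecarboxylation as above then gives the secondary C5 radical, which takes up hydrogen from the thiol formed in the flask, and the sequence comes back to the route at 15.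

3. Step 5. Ozone may not discriminate well enough between the two trisubstituted alkenes, so that cleavage of the allylic silyloxy alkene or double cleavage erodes the material. Fallback (two-stage cleavage with a more selective electrophile): it sets out from 6. One equivalent of mCPBA in CH2Cl2 at −20 °C should epoxidise the isolated, more electron-rich alkene to the 9,10-epoxide F7. Periodic acid H5IO6 in THF–H2O at 0 °C then cleaves F7 and comes back to the route at aldehyde 8.

**Further compounds**
F1 | step 8 | (2E,4R,6R)-6-(tert-butyldimethylsilyloxy)-4,8-dimethylnona-2,7-dienoic acid | OC(=O)/C=C/[C@H](C)C[C@H](C=C(C)C)O[Si](C)(C)C(C)(C)C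
F2 | step 8 | mixed pivalic anhydride of F1 | CC(C)(C)C(=O)OC(=O)/C=C/[C@H](C)C[C@H](C=C(C)C)O[Si](C)(C)C(C)(C)C
F3 | step 8 | (S)-4-benzyl-3-[(2E,4R,6R)-6-(tert-butyldimethylsilyloxy)-4,8-dimethylnona-2,7-dienoyl]oxazolidin-2-one | O=C(/C=C/[C@H](C)C[C@H](C=C(C)C)O[Si](C)(C)C(C)(C)C)N1[C@@H](Cc2ccccc2)COC1=O
F4 | step 8 | imide cycloadduct (C5 acyl oxazolidinone analogue of 14) | CC(=O)O[C@@H]1C=C(C)[C@H](O[Si](C)(C)C(C)(C)C)[C@H](C(=O)N2[C@@H](Cc3ccccc3)COC2=O)[C@H]1[C@H](C)C[C@H](C=C(C)C)O[Si](C)(C)C(C)(C)C
F5 | step 8 | C1 hydroxy C5 carboxylic acid | O[C@@H]1C=C(C)[C@H](O[Si](C)(C)C(C)(C)C)[C@H](C(O)=O)[C@H]1[C@H](C)C[C@H](C=C(C)C)O[Si](C)(C)C(C)(C)C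
F6 | step 9 | C1 acetoxy C5 carboxylic acid | CC(=O)O[C@@H]1C=C(C)[C@H](O[Si](C)(C)C(C)(C)C)[C@H](C(O)=O)[C@H]1[C@H](C)C[C@H](C=C(C)C)O[Si](C)(C)C(C)(C)C
F7 | step 5 | 9,10-epoxide of 6 | CC1(C)OC1CC[C@H](C)C[C@H](C=C(C)C)O[Si](C)(C)C(C)(C)C
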